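**Plan**
- Retrosynthesis: the six isopropyl ethers come off last. The two pyranone O1–C2 bonds are cut next, then both C2–C3 bonds at once (two O-to-C acyl transfers), then the two aryl ester C–O bonds, and finally the C8–C3' biaryl bond.
- Enabling feature: in each flavone unit C2 is an aroyl carbon, C3 an acetyl methyl carbon and O1 a phenol oxygen ortho to that acetyl. Ring A of the chrysoeriol unit can therefore carry an acetyl beside an O-vanilloyl ester, and ring B of the apigenin unit can carry its future C2 as a carboxyl esterified with an ortho-acetylphenol.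
- Forward: a Suzuki coupling first joins ring A of the chrysoeriol unit to ring B of the apigenin unit. The two esters are then attached, one base treatment forms both 1,3-diketones, acid closes both pyranone rings together, and BCl3 frees six phenols while the methyl ether stays.
- Stereochemistry: the target has no stereocentre, so none has to be set.

Key step: step 12

Remark: the target SMILES gives no descriptor for the biaryl axis, so the axis is treated as configurationally undefined; 1,3-diketones are drawn as diketo tautomers.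

Step 1
Reactants: 1 2',4',6'-trihydroxyacetophenone
Product: 2 1-(2-hydroxy-4,6-diisopropoxyphenyl)ethan-1-one
Conditions: 2-bromopropane (2.3 equiv), K2CO3, DMF, 50 °C
Reagents that add atoms: 2-bromopropane, CC(C)Br
Why: Williamson etherification should take only the two non-chelated phenols, because the third is hydrogen bonded to the acetyl carbonyl and is the least nucleophilic.

Step 2
Reactants: 2 1-(2-hydroxy-4,6-diisopropoxyphenyl)ethan-1-one
Product: 3 1-(2-hydroxy-3-iodo-4,6-diisopropoxyphenyl)ethan-1-one
Conditions: N-iodosuccinimide (1.0 equiv), CF3CO2H (cat.), MeCN, 0 °C to rt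
Reagents that add atoms: N-iodosuccinimide, O=C1CCC(=O)N1I
Why: Electrophilic aromatic iodination should go ortho to the free phenol (C3), since the only other open position lies between two bulky isopropoxy groups, and one equivalent of reagent limits diiodination.

Step 3
Reactants: 4 3-bromo-4-hydroxybenzoic acid
Product: 5 tert-butyl 3-bromo-4-hydroxybenzoate
Conditions: Me2NCH(OtBu)2 (4 equiv), toluene, 80 °C
Reagents that add atoms: N,N-dimethylformamide di-tert-butyl acetal, CN(C)C(OC(C)(C)C)OC(C)(C)C
Why: Esterification with a formamide acetal transfers the tert-butyl group to the carboxylate under neutral conditions and is expected to leave the less acidic phenol free.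

Step 4
Reactants: 5 tert-butyl 3-bromo-4-hydroxybenzoate
Product: 6 tert-butyl 3-bromo-4-isopropoxybenzoate
Conditions: 2-bromopropane (1.5 equiv), K2CO3, DMF, 60 °C
Reagents that add atoms: 2-bromopropane, CC(C)Br
Why: Williamson etherification of the phenol should proceed cleanly, as the tert-butyl ester is inert to carbonate.

Step 5
Reactants: 6 tert-butyl 3-bromo-4-isopropoxybenzoate
Product: 7 tert-butyl 4-isopropoxy-3-(4,4,5,5-tetramethyl-1,3,2-dioxaborolan-2-yl)benzoate
Conditions: B2pin2 (1.2 equiv), PdCl2(dppf) (3 mol %), KOAc, 1,4-dioxane, 90 °C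
Reagents that add atoms: bis(pinacolato)diboron, CC1(C)OB(OC1(C)C)B1OC(C)(C)C(C)(C)O1
Why: Miyaura borylation of the aryl bromide should give the pinacol boronate, with acetate too weak a base to start a competing Suzuki homocoupling or to harm the tert-butyl ester.

Step 6
Reactants: 3 1-(2-hydroxy-3-iodo-4,6-diisopropoxyphenyl)ethan-1-one; 7 tert-butyl 4-isopropoxy-3-(4,4,5,5-tetramethyl-1,3,2-dioxaborolan-2-yl)benzoate
Product: 8 tert-butyl 3-(3-acetyl-2-hydroxy-4,6-diisopropoxyphenyl)-4-isopropoxybenzoate
Conditions: Pd(OAc)2 (5 mol %), SPhos (10 mol %), K3PO4, toluene/H2O 10:1, 90 °C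
Reagents that add atoms: none
Why: Suzuki–Miyaura coupling with a dialkylbiarylphosphine ligand is the standard way to a biaryl with three ortho substituents, the aryl iodide remains reactive as its phenoxide, and the ketone and tert-butyl ester tolerate aqueous phosphate.

Step 7
Reactants: 9 vanillic acid
Product: 11 4-isopropoxy-3-methoxybenzoic acid, via isopropyl 4-isopropoxy-3-methoxybenzoate 10 (not isolated)
Conditions: 2-bromopropane (3 equiv), K2CO3, DMF, 70 °C; then NaOH, MeOH/H2O, 60 °C; then HCl (aq) to pH 2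
Reagents that add atoms: 2-bromopropane, CC(C)Br; sodium hydroxide, [Na+].[OH-]
Why: Exhaustive alkylation (Williamson ether formation plus carboxylate alkylation) followed by saponification of the isopropyl ester should leave the aryl isopropyl ether as the only new group.

Step 8
Reactants: 11 4-isopropoxy-3-methoxybenzoic acid
Product: 12 4-isopropoxy-3-methoxybenzoyl chloride
Conditions: (COCl)2 (1.5 equiv), DMF (cat.), CH2Cl2, 0 °C to rt; concentrated and used crude
Reagents that add atoms: oxalyl chloride, O=C(Cl)C(=O)Cl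
Why: Acid chloride formation through the Vilsmeier-type chloroiminium catalyst is routine for alkoxybenzoic acids and does not touch the aryl ethers.

Step 9
Reactants: 8 tert-butyl 3-(3-acetyl-2-hydroxy-4,6-diisopropoxyphenyl)-4-isopropoxybenzoate; 12 4-isopropoxy-3-methoxybenzoyl chloride
Product: 13 tert-butyl 3-[3-acetyl-2-(4-isopropoxy-3-methoxybenzoyloxy)-4,6-diisopropoxyphenyl]-4-isopropoxybenzoate
Conditions: 12 (1.5 equiv), Et3N, DMAP (0.3 equiv), CH2Cl2, 0 °C to 40 °C
Reagents that add atoms: none
Why: DMAP-catalysed O-acylation through the acylpyridinium ion should reach even this hindered, hydrogen-bonded phenol, and the amine base is too weak to enolise the acetyl group, so no acyl transfer starts early.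

Step 10
Reactants: 13 tert-butyl 3-[3-acetyl-2-(4-isopropoxy-3-methoxybenzoyloxy)-4,6-diisopropoxyphenyl]-4-isopropoxybenzoate
Product: 14 3-[3-acetyl-2-(4-isopropoxy-3-methoxybenzoyloxy)-4,6-diisopropoxyphenyl]-4-isopropoxybenzoic acid
Conditions: CF3CO2H/CH2Cl2 1:4, 0 °C to rt
Reagents that add atoms: none
Why: Acidolysis of the tert-butyl ester by alkyl–oxygen cleavage (loss of 2-methylpropene) is orthogonal to the base-labile aryl ester and to the aryl isopropyl ethers, which are stable to CF3CO2H at room temperature.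

Step 11
Reactants: 14 3-[3-acetyl-2-(4-isopropoxy-3-methoxybenzoyloxy)-4,6-diisopropoxyphenyl]-4-isopropoxybenzoic acid; 2 1-(2-hydroxy-4,6-diisopropoxyphenyl)ethan-1-one
Product: 15 2-acetyl-3,5-diisopropoxyphenyl 3-[3-acetyl-2-(4-isopropoxy-3-methoxybenzoyloxy)-4,6-diisopropoxyphenyl]-4-isopropoxybenzoate (biaryl bis-ester)
Conditions: 2 (1.3 equiv), N,N'-diisopropylcarbodiimide (1.5 equiv), DMAP (0.3 equiv), CH2Cl2, rt
Reagents that add atoms: none
Why: Steglich esterification through the acyl-DMAP intermediate is a standard way to make aryl esters of ortho-hydroxyacetophenones, and its near-neutral conditions should leave the existing hindered aryl ester in place.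

Step 12
Reactants: 15 biaryl bis-ester
Product: 16 1-(2-hydroxy-3-{5-[3-(2-hydroxy-4,6-diisopropoxyphenyl)-3-oxopropanoyl]-2-isopropoxyphenyl}-4,6-diisopropoxyphenyl)-3-(4-isopropoxy-3-methoxyphenyl)propane-1,3-dione (biaryl bis-1,3-diketone)
Conditions: LiN(SiMe3)2 (6 equiv), THF, −78 °C to rt; then HCl (1 M aq)
Reagents that add atoms: none
Why: Excess amide base turns both methyl ketones into lithium enolates, each enolate carbon adds to the ester carbonyl held on the oxygen ortho to it through a six-membered cyclic transition state, and each tetrahedral intermediate collapses to a phenoxide and a 1,3-diketone whose immediate deprotonation drives the transfer forward. The closest known reaction is the Baker–Venkataraman rearrangement of ortho-aroyloxyacetophenones, run here at two sites of one substrate. No ring closes and no stereocentre forms; the new bonds are C2–C3 of the chrysoeriol unit (ring A acetyl carbon to the vanilloyl carbon) and C2–C3 of the apigenin unit (acetyl carbon of the phloroglucinol ring to the carboxyl carbon of ring B). The selectivity needed is that each enolate takes its own neighbouring ester, which the substrate secures because only that pairing offers a six-membered transition state, while a crossed transfer would have to bridge meta positions across the biaryl or occur between molecules, and the non-nucleophilic base avoids ester cleavage. Because the ring A ester oxygen lies next to the biaryl carbon, the phenol set free there later becomes O1 beside C8, which fixes the 8-aryl pattern.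

Step 13
Reactants: 16 biaryl bis-1,3-diketone
Product: 17 5,7-diisopropoxy-8-[5-(5,7-diisopropoxy-4-oxo-4H-chromen-2-yl)-2-isopropoxyphenyl]-2-(4-isopropoxy-3-methoxyphenyl)-4H-chromen-4-one
Conditions: p-TsOH·H2O (0.5 equiv), toluene, 90 °C
Reagents that add atoms: none
Why: Acid-catalysed cyclodehydration of ortho-hydroxyaryl 1,3-diketones, the closing stage of the Baker–Venkataraman flavone synthesis, should have each free phenol add to the distal aroyl carbonyl in a 6-exo-trig hemiketalisation and then lose water to give both 4-pyranone rings, under sulfonic acid conditions that aryl isopropyl ethers tolerate.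

Step 14
Reactants: 17 hexa-O-isopropyl biflavone
Product: 18 5,7-dihydroxy-8-[5-(5,7-dihydroxy-4-oxo-4H-chromen-2-yl)-2-hydroxyphenyl]-2-(4-hydroxy-3-methoxyphenyl)-4H-chromen-4-one (CNP0179340.0)
Conditions: BCl3 (12 equiv), CH2Cl2, −78 °C to rt; then H2O
Reagents that add atoms: none
Why: Lewis-acid dealkylation with BCl3 cleaves aryl isopropyl ethers through the stabilised secondary cation far more readily than an aryl methyl ether with no neighbouring carbonyl to chelate boron, so all six isopropyl groups should fall while the 3'-methoxy group is kept.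

**Compound list**
1 | 2',4',6'-trihydroxyacetophenone | CC(=O)c1c(O)cc(O)cc1O | starting material
2 | 1-(2-hydroxy-4,6-diisopropoxyphenyl)ethan-1-one | CC(=O)c1c(O)cc(OC(C)C)cc1OC(C)C | intermediate
3 | 1-(2-hydroxy-3-iodo-4,6-diisopropoxyphenyl)ethan-1-one | CC(=O)c1c(O)c(I)c(OC(C)C)cc1OC(C)C | intermediate
4 | 3-bromo-4-hydroxybenzoic acid | OC(=O)c1ccc(O)c(Br)c1 | starting material
5 | tert-butyl 3-bromo-4-hydroxybenzoate | CC(C)(C)OC(=O)c1ccc(O)c(Br)c1 | intermediate
6 | tert-butyl 3-bromo-4-isopropoxybenzoate | CC(C)Oc1ccc(C(=O)OC(C)(C)C)cc1Br | intermediate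
7 | tert-butyl 4-isopropoxy-3-(4,4,5,5-tetramethyl-1,3,2-dioxaborolan-2-yl)benzoate | CC(C)Oc1ccc(C(=O)OC(C)(C)C)cc1B1OC(C)(C)C(C)(C)O1 | intermediate
8 | tert-butyl 3-(3-acetyl-2-hydroxy-4,6-diisopropoxyphenyl)-4-isopropoxybenzoate | CC(=O)c1c(OC(C)C)cc(OC(C)C)c(-c2cc(C(=O)OC(C)(C)C)ccc2OC(C)C)c1O | intermediate
9 | vanillic acid | COc1cc(C(=O)O)ccc1O | starting material
10 | isopropyl 4-isopropoxy-3-methoxybenzoate | COc1cc(C(=O)OC(C)C)ccc1OC(C)C | intermediate
11 | 4-isopropoxy-3-methoxybenzoic acid | COc1cc(C(=O)O)ccc1OC(C)C | intermediate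
12 | 4-isopropoxy-3-methoxybenzoyl chloride | COc1cc(C(=O)Cl)ccc1OC(C)C | intermediate
13 | tert-butyl 3-[3-acetyl-2-(4-isopropoxy-3-methoxybenzoyloxy)-4,6-diisopropoxyphenyl]-4-isopropoxybenzoate | CC(=O)c1c(OC(C)C)cc(OC(C)C)c(-c2cc(C(=O)OC(C)(C)C)ccc2OC(C)C)c1OC(=O)c1ccc(OC(C)C)c(OC)c1 | intermediate
14 | 3-[3-acetyl-2-(4-isopropoxy-3-methoxybenzoyloxy)-4,6-diisopropoxyphenyl]-4-isopropoxybenzoic acid | CC(=O)c1c(OC(C)C)cc(OC(C)C)c(-c2cc(C(=O)O)ccc2OC(C)C)c1OC(=O)c1ccc(OC(C)C)c(OC)c1 | intermediate
15 | 2-acetyl-3,5-diisopropoxyphenyl 3-[3-acetyl-2-(4-isopropoxy-3-methoxybenzoyloxy)-4,6-diisopropoxyphenyl]-4-isopropoxybenzoate (biaryl bis-ester) | CC(=O)c1c(OC(C)C)cc(OC(C)C)c(-c2cc(C(=O)Oc3cc(OC(C)C)cc(OC(C)C)c3C(C)=O)ccc2OC(C)C)c1OC(=O)c1ccc(OC(C)C)c(OC)c1 | intermediate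
16 | 1-(2-hydroxy-3-{5-[3-(2-hydroxy-4,6-diisopropoxyphenyl)-3-oxopropanoyl]-2-isopropoxyphenyl}-4,6-diisopropoxyphenyl)-3-(4-isopropoxy-3-methoxyphenyl)propane-1,3-dione (biaryl bis-1,3-diketone) | COc1cc(C(=O)CC(=O)c2c(OC(C)C)cc(OC(C)C)c(-c3cc(C(=O)CC(=O)c4c(O)cc(OC(C)C)cc4OC(C)C)ccc3OC(C)C)c2O)ccc1OC(C)C | intermediate
17 | 5,7-diisopropoxy-8-[5-(5,7-diisopropoxy-4-oxo-4H-chromen-2-yl)-2-isopropoxyphenyl]-2-(4-isopropoxy-3-methoxyphenyl)-4H-chromen-4-one | COc1cc(-c2cc(=O)c3c(OC(C)C)cc(OC(C)C)c(-c4cc(-c5cc(=O)c6c(OC(C)C)cc(OC(C)C)cc6o5)ccc4OC(C)C)c3o2)ccc1OC(C)C | intermediate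
18 | 5,7-dihydroxy-8-[5-(5,7-dihydroxy-4-oxo-4H-chromen-2-yl)-2-hydroxyphenyl]-2-(4-hydroxy-3-methoxyphenyl)-4H-chromen-4-one (CNP0179340.0) | COc1cc(-c2cc(=O)c3c(O)cc(O)c(-c4cc(-c5cc(=O)c6c(O)cc(O)cc6o5)ccc4O)c3o2)ccc1O | target

**Count and risks**
Total steps: 14. Longest linear sequence: 10 steps (4 → 5 → 6 → 7 → 8 → 13 → 14 → 15 → 16 → 17 → 18, that is steps 3, 4, 5, 6, 9, 10, 11, 12, 13, 14).

The three steps most likely to fail:

1. Step 12, the twofold acyl transfer. The transfer at the crowded ring A ester may lag behind the one on the other side, so that long exposure to base brings aryl ester cleavage or a mixture of half-rearranged material. The fallback sets out from 13 and returns at 17, running the two transfers one after the other. Compound 13, in which only the ring A ester can react, is treated with LiN(SiMe3)2 in THF to give the ring A 1,3-diketone tert-butyl ester F1. p-TsOH·H2O in toluene at 90 °C, followed by CF3CO2H/CH2Cl2, closes the first pyranone and cleaves the tert-butyl ester to give the flavone carboxylic acid F2. Steglich esterification with 2 (N,N'-diisopropylcarbodiimide, DMAP) gives the flavone aryl ester F3. A second Baker–Venkataraman rearrangement, now with a single ester in the molecule, gives the flavone 1,3-diketone F4, and acid-catalysed cyclodehydration delivers 17.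

2. Step 6, the hindered Suzuki coupling. Protodeboronation of the ortho-alkoxy boronate may outrun a coupling slowed by the ortho phenoxide and the two flanking substituents on the iodide. The fallback sets out from 3 and returns at 8, masking the phenol during the coupling. Benzylation of 3 (BnBr, K2CO3, DMF) gives the benzyl ether F5. Coupling with 7 (Pd(OAc)2, SPhos, K3PO4) gives the benzyl-protected biaryl F6. Hydrogenolysis (H2, Pd/C, EtOAc) frees the phenol and returns 8.

3. Step 9, acylation of the phenol. O-Acylation of a phenol that is hydrogen bonded to the acetyl group and boxed in by the new aryl ring may be slow or incomplete, and stronger base would invite premature enolisation. The fallback sets out from 3 and returns at 13, installing the ester before the biaryl bond. Acylation of the less hindered 3 with 12 (Et3N, DMAP, CH2Cl2) gives the iodo aryl ester F7. This is coupled with 7 under anhydrous fluoride conditions (Pd(OAc)2, SPhos, KF, 1,4-dioxane, 80 °C) to give 13 directly, bypassing 8.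

**Further compounds**
F1 | step 12 | ring A 1,3-diketone tert-butyl ester (tert-butyl 3-{2-hydroxy-4,6-diisopropoxy-3-[3-(4-isopropoxy-3-methoxyphenyl)-3-oxopropanoyl]phenyl}-4-isopropoxybenzoate) | COc1cc(C(=O)CC(=O)c2c(OC(C)C)cc(OC(C)C)c(-c3cc(C(=O)OC(C)(C)C)ccc3OC(C)C)c2O)ccc1OC(C)C
F2 | step 12 | flavone carboxylic acid (3-[5,7-diisopropoxy-2-(4-isopropoxy-3-methoxyphenyl)-4-oxo-4H-chromen-8-yl]-4-isopropoxybenzoic acid) | COc1cc(-c2cc(=O)c3c(OC(C)C)cc(OC(C)C)c(-c4cc(C(=O)O)ccc4OC(C)C)c3o2)ccc1OC(C)C
F3 | step 12 | flavone aryl ester (2-acetyl-3,5-diisopropoxyphenyl 3-[5,7-diisopropoxy-2-(4-isopropoxy-3-methoxyphenyl)-4-oxo-4H-chromen-8-yl]-4-isopropoxybenzoate) | COc1cc(-c2cc(=O)c3c(OC(C)C)cc(OC(C)C)c(-c4cc(C(=O)Oc5cc(OC(C)C)cc(OC(C)C)c5C(C)=O)ccc4OC(C)C)c3o2)ccc1OC(C)C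
F4 | step 12 | flavone 1,3-diketone (1-(2-hydroxy-4,6-diisopropoxyphenyl)-3-{3-[5,7-diisopropoxy-2-(4-isopropoxy-3-methoxyphenyl)-4-oxo-4H-chromen-8-yl]-4-isopropoxyphenyl}propane-1,3-dione) | COc1cc(-c2cc(=O)c3c(OC(C)C)cc(OC(C)C)c(-c4cc(C(=O)CC(=O)c5c(O)cc(OC(C)C)cc5OC(C)C)ccc4OC(C)C)c3o2)ccc1OC(C)C
F5 | step 6 | benzyl ether (1-(2-benzyloxy-3-iodo-4,6-diisopropoxyphenyl)ethan-1-one) | CC(=O)c1c(OCc2ccccc2)c(I)c(OC(C)C)cc1OC(C)C
F6 | step 6 | benzyl-protected biaryl (tert-butyl 3-(3-acetyl-2-benzyloxy-4,6-diisopropoxyphenyl)-4-isopropoxybenzoate) | CC(=O)c1c(OC(C)C)cc(OC(C)C)c(-c2cc(C(=O)OC(C)(C)C)ccc2OC(C)C)c1OCc1ccccc1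
F7 | step 9 | iodo aryl ester (2-acetyl-6-iodo-3,5-diisopropoxyphenyl 4-isopropoxy-3-methoxybenzoate) | CC(=O)c1c(OC(C)C)cc(OC(C)C)c(I)c1OC(=O)c1ccc(OC(C)C)c(OC)c1
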